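**Assumption:** atom labels C1–C15 are germacrane numbering of the target; methyl 4-bromobut-2-ynoate and ICH2Bpin are taken as purchasable. Catalyst antipodes in steps 5, 11 and 13 are chosen by the facial arguments given and are not confirmed by precedent on these substrates; the opposite antipode is used if the sense is reversed.

## Retrosynthetic overview

1. Target ⇒ late peracid epoxidation of the 1(10)-olefin (1,10-oxirane formed last) and C8 esterification with a (2S,3R)-epoxy acid made by organocatalytic epoxidation of tiglic aldehyde.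
2. 8β-Hydroxy germacranolide ⇒ one-pot C6–C7 macro-allylboration (ten-membered carbocycle first) and lactonisation (γ-lactone second) of a linear Z-enal / 2-methoxycarbonyl allylboronate.
3. Allylboronate ⇒ ynoate (hydroalumination, CH2Bpin transfer) ⇒ [2,3]-Wittig rearrangement of a 4-alkoxybut-2-ynoate (C8–C9 bond, C8–O stereocentre, E-1(10) olefin).
4. Ynoate ether ⇒ anti-1,3-diol monobenzoate (Evans–Tishchenko) ⇒ organocatalytic Mukaiyama aldol of a Z-enal (from but-2-yn-1-ol) with the enoxysilane of 3-methylbut-3-en-2-one (C3, first stereocentre).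
5. Stereochemical relay: C3 → C1 (1,3-anti) → C8 ([2,3] shift) → C6/C7 (macrocyclisation) → C1/C10 (epoxidation).

## Route

Step 1
Reactants: 1 but-2-yn-1-ol
Product: 3 (Z)-3-iodobut-2-en-1-ol, via sodium oxa-aluminate 2 (not isolated)
Conditions: NaAlH2(OCH2CH2OMe)2, Et2O, 0 °C to rt; then I2, −78 °C to rt; aq. KNaC4H4O6
Reagents that add atoms: sodium bis(2-methoxyethoxy)aluminium dihydride [Na+].COCCO[AlH2-]OCCOC (Al, Na and alkoxy ligands in 2 only); iodine II
Why: Hydroxyl-directed trans-hydroalumination of the propargylic alcohol puts aluminium on C4 in a five-membered alanate, and iodinolysis with retention gives the Z-iodide that fixes the Z-4,5 olefin of the target.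

Step 2
Reactants: 3 (Z)-3-iodobut-2-en-1-ol
Product: 4 (Z)-triethyl[(3-iodobut-2-en-1-yl)oxy]silane
Conditions: Et3SiCl, imidazole, CH2Cl2, 0 °C
Reagents that add atoms: chlorotriethylsilane CC[Si](Cl)(CC)CC
Why: Standard silylation; the primary triethylsilyl ether is chosen because it can later be oxidised directly to the aldehyde.

Step 3
Reactants: 4 (Z)-triethyl[(3-iodobut-2-en-1-yl)oxy]silane
Product: 6 (Z)-2-methyl-4-(triethylsilyloxy)but-2-enal, via alkenyllithium 5 (not isolated)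
Conditions: tBuLi (2.1 equiv), Et2O, −78 °C; then DMF, −78 to 0 °C; H2O
Reagents that add atoms: tert-butyllithium [Li]C(C)(C)C (Li of 5 only); N,N-dimethylformamide CN(C)C=O
Why: Iodine–lithium exchange is stereoretentive at −78 °C and formylation of the alkenyllithium with DMF (Bouveault-type) gives the Z-enal with the silyl ether intact.

Step 4
Reactants: 7 3-methylbut-3-en-2-one
Product: 8 trimethyl[(3-methylbuta-1,3-dien-2-yl)oxy]silane
Conditions: Me3SiOTf, Et3N, Et2O, 0 °C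
Reagents that add atoms: trimethylsilyl trifluoromethanesulfonate C[Si](C)(C)OS(=O)(=O)C(F)(F)F
Why: Soft enolisation of the methyl ketone (silyl enol ether formation) gives the 2-silyloxydiene used as the aldol nucleophile.

Step 5
Reactants: 6 (Z)-2-methyl-4-(triethylsilyloxy)but-2-enal; 8 trimethyl[(3-methylbuta-1,3-dien-2-yl)oxy]silane
Product: 9 (5S,6Z)-5-hydroxy-2,6-dimethyl-8-(triethylsilyloxy)octa-1,6-dien-3-one
Conditions: SiCl4 (1.2 equiv), (S,S)-Denmark bisphosphoramide (pentane-1,5-diyl-linked bis(N,N'-dimethyl-1,1'-binaphthyl-2,2'-diamine phosphoramide), 5 mol %), iPr2NEt (10 mol %), CH2Cl2, −78 °C; aq. NaHCO3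
Reagents that add atoms: none
Why: Lewis-base-catalysed Mukaiyama aldol, in which the chiral phosphoramide-bound trichlorosilyl cation activates the enal and the enoxysilane adds to its Si face through an open transition state, setting C3 (S) as the first stereocentre from achiral partners.

Step 6
Reactants: 9 (5S,6Z)-5-hydroxy-2,6-dimethyl-8-(triethylsilyloxy)octa-1,6-dien-3-one
Product: 10 (3S,5S,6Z)-3-hydroxy-2,6-dimethyl-8-(triethylsilyloxy)octa-1,6-dien-5-yl benzoate
Conditions: PhCHO (5 equiv), SmI2 (30 mol %), THF, −10 °C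
Reagents that add atoms: benzaldehyde O=Cc1ccccc1
Why: Evans–Tishchenko reduction, in which the samarium-bound hemiacetal of the C3 hydroxyl and benzaldehyde delivers hydride through a six-membered chair to the C1 ketone, giving the 1,3-anti (1S) alcohol and installing the C3 benzoate of the target in the same step.

Step 7
Reactants: 10 (3S,5S,6Z)-3-hydroxy-2,6-dimethyl-8-(triethylsilyloxy)octa-1,6-dien-5-yl benzoate; 11 methyl 4-bromobut-2-ynoate
Product: 12 methyl 4-{[(3S,5S,6Z)-5-(benzoyloxy)-2,6-dimethyl-8-(triethylsilyloxy)octa-1,6-dien-3-yl]oxy}but-2-ynoate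
Conditions: Ag2O (2 equiv), 4 Å MS, CH2Cl2, rt, dark
Reagents that add atoms: none
Why: Silver-oxide-promoted Williamson-type O-alkylation with the activated propargylic bromide is neutral enough to avoid 1,3-benzoyl migration.

Step 8
Reactants: 12 methyl 4-{[(3S,5S,6Z)-5-(benzoyloxy)-2,6-dimethyl-8-(triethylsilyloxy)octa-1,6-dien-3-yl]oxy}but-2-ynoate
Product: 15 methyl (4R,6E,9S,10Z)-9-(benzoyloxy)-4-(tert-butyldimethylsilyloxy)-6,10-dimethyl-12-(triethylsilyloxy)dodeca-6,10-dien-2-ynoate, via lithium cumulenolate 13 (not isolated), via lithium alkoxide 14 (not isolated)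
Conditions: LiN(SiMe3)2 (1.2 equiv), THF, −78 to −40 °C; then tBuMe2SiOTf, −78 to 0 °C
Reagents that add atoms: lithium bis(trimethylsilyl)amide [Li]N([Si](C)(C)C)[Si](C)(C)C (Li of 13 and 14 only); tert-butyldimethylsilyl trifluoromethanesulfonate CC(C)(C)[Si](C)(C)OS(=O)(=O)C(F)(F)F
Why: Proposed new method: γ-deprotonation of the 4-alkoxybut-2-ynoate gives an ester-stabilised propargyl/allenyl (cumulenolate) anion whose carbanion carbon C8 attacks the olefin terminus C9 in a five-membered envelope [2,3]-Wittig transition state with the C2 chain pseudo-equatorial (E-1(10) olefin) and the alkynyl ester exo, so the (S)-C1–O centre is transferred to (R)-C8–O and the alkoxide is silylated in the same flask; the closest known reactions are the [2,3]-Wittig rearrangement of allyl propargyl ethers and of ester enolates of α-allyloxy acetates.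

Step 9
Reactants: 15 methyl (4R,6E,9S,10Z)-9-(benzoyloxy)-4-(tert-butyldimethylsilyloxy)-6,10-dimethyl-12-(triethylsilyloxy)dodeca-6,10-dien-2-ynoate
Product: 17 methyl (2Z,4R,6E,9S,10Z)-9-(benzoyloxy)-4-(tert-butyldimethylsilyloxy)-6,10-dimethyl-2-[(4,4,5,5-tetramethyl-1,3,2-dioxaborolan-2-yl)methyl]-12-(triethylsilyloxy)dodeca-2,6,10-trienoate, via alkenylalane 16 (not isolated)
Conditions: iBu2AlH (1.2 equiv), HMPA, THF, 0 °C; then ICH2Bpin, 0 °C to rt; aq. KNaC4H4O6
Reagents that add atoms: diisobutylaluminium hydride CC(C)C[AlH]CC(C)C (Al(iBu)2 of 16 only); 2-(iodomethyl)-4,4,5,5-tetramethyl-1,3,2-dioxaborolane ICB1OC(C)(C)C(C)(C)O1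
Why: Conjugate syn-hydroalumination of the ynoate by iBu2AlH·HMPA gives the α-aluminio acrylate (H and Al cis), whose boron ate complex with ICH2Bpin undergoes 1,2-migration with loss of iodide (Matteson-type homologation) to give the 2-alkoxycarbonyl allylboronate with C8 trans to the CH2B terminus.

Step 10
Reactants: 17 methyl (2Z,4R,6E,9S,10Z)-9-(benzoyloxy)-4-(tert-butyldimethylsilyloxy)-6,10-dimethyl-2-[(4,4,5,5-tetramethyl-1,3,2-dioxaborolan-2-yl)methyl]-12-(triethylsilyloxy)dodeca-2,6,10-trienoate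
Product: 18 methyl (2Z,4R,6E,9S,10Z)-9-(benzoyloxy)-4-(tert-butyldimethylsilyloxy)-6,10-dimethyl-12-oxo-2-[(4,4,5,5-tetramethyl-1,3,2-dioxaborolan-2-yl)methyl]dodeca-2,6,10-trienoate
Conditions: (COCl)2, DMSO, CH2Cl2, −78 °C; then 17, −78 to −40 °C; Et3N, to 0 °C
Reagents that add atoms: none
Why: Swern oxidation cleaves and oxidises the primary triethylsilyl ether directly to the Z-enal while the secondary tert-butyldimethylsilyl ether, the benzoate and the ester-deactivated allylboronate are untouched.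

Step 11
Reactants: 18 methyl (2Z,4R,6E,9S,10Z)-9-(benzoyloxy)-4-(tert-butyldimethylsilyloxy)-6,10-dimethyl-12-oxo-2-[(4,4,5,5-tetramethyl-1,3,2-dioxaborolan-2-yl)methyl]dodeca-2,6,10-trienoate
Product: 20 3β-benzoyloxy-8β-(tert-butyldimethylsilyloxy)germacra-1(10)E,4Z,11(13)-trien-12,6α-olide (H-6β and H-7α), via macrocyclic pinacol borate 19 (not isolated)
Conditions: (S)-TRIP (3,3'-bis(2,4,6-triisopropylphenyl)-1,1'-binaphthyl-2,2'-diyl hydrogen phosphate, 10 mol %), 4 Å MS, toluene (2 mM), 40 °C; then 70 °C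
Reagents that add atoms: none
Why: Proposed new method: a chiral-phosphoric-acid-catalysed macrocyclising allylboration–lactonisation, in which the acid hydrogen-bonds to a pinacol oxygen (raising boron Lewis acidity) and to the formyl hydrogen, the Z-enal is attacked on its Si face by C7 through a closed six-membered chair transition state with C5 and C8 both pseudo-equatorial (6,7-anti adduct, C6 R and C7 as in the target, catalyst control overriding the remote C8 bias), and the resulting O–Bpin alkoxide closes the trans-fused γ-lactone with loss of MeOBpin; the closest known reactions are the intermolecular phosphoric-acid-catalysed allylboration of aldehydes with allyl pinacolboronates and the acid-catalysed addition of 2-alkoxycarbonyl allylboronates to aldehydes that gives α-methylene γ-lactones.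

Step 12
Reactants: 20 3β-benzoyloxy-8β-(tert-butyldimethylsilyloxy)germacra-1(10)E,4Z,11(13)-trien-12,6α-olide
Product: 21 3β-benzoyloxy-8β-hydroxygermacra-1(10)E,4Z,11(13)-trien-12,6α-olide
Conditions: HF·pyridine, pyridine, THF, 0 °C to rt
Reagents that add atoms: none
Why: Fluoride-mediated desilylation under buffered conditions leaves the benzoate, the α-methylene lactone and the skipped diene intact.

Step 13
Reactants: 22 (E)-2-methylbut-2-enal
Product: 23 (2S,3R)-2,3-dimethyloxirane-2-carbaldehyde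
Conditions: 9-amino(9-deoxy)epiquinidine·2 CF3CO2H (10 mol %), 50% aq. H2O2, dioxane, 50 °C
Reagents that add atoms: hydrogen peroxide OO
Why: Iminium-catalysed asymmetric Weitz–Scheffer epoxidation of an α-branched enal with a cinchona primary amine salt, which closes with retention of the E geometry (methyls cis) and sets both oxirane centres; the quinine-derived pseudoenantiomer is used if the quinidine-derived salt gives the (2R,3S) antipode.

Step 14
Reactants: 23 (2S,3R)-2,3-dimethyloxirane-2-carbaldehyde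
Product: 24 (2S,3R)-2,3-dimethyloxirane-2-carboxylic acid
Conditions: NaClO2, NaH2PO4, 2-methylbut-2-ene, tBuOH/H2O, 0 °C
Reagents that add atoms: sodium chlorite [Na+].[O-]Cl=O
Why: Pinnick oxidation converts the aldehyde to the acid without opening or epimerising the oxirane.

Step 15
Reactants: 21 3β-benzoyloxy-8β-hydroxygermacra-1(10)E,4Z,11(13)-trien-12,6α-olide; 24 (2S,3R)-2,3-dimethyloxirane-2-carboxylic acid
Product: 25 3β-benzoyloxy-8β-[(2S,3R)-2,3-dimethyloxirane-2-carbonyloxy]germacra-1(10)E,4Z,11(13)-trien-12,6α-olide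
Conditions: DCC, DMAP, CH2Cl2, 0 °C to rt
Reagents that add atoms: none
Why: Steglich esterification of the 8β-hydroxyl with the preformed, configurationally fixed epoxy acid.

Step 16
Reactants: 25 3β-benzoyloxy-8β-[(2S,3R)-2,3-dimethyloxirane-2-carbonyloxy]germacra-1(10)E,4Z,11(13)-trien-12,6α-olide
Product: 26 CNP0324463.4, (1R,3S,6R,7R,8R,10R)-3-benzoyloxy-1,10-epoxy-8-[(2S,3R)-2,3-dimethyloxirane-2-carbonyloxy]germacra-4Z,11(13)-dien-12,6-olide (1β,10α-oxirane)
Conditions: mCPBA (1.1 equiv), NaHCO3, CH2Cl2, 0 °C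
Reagents that add atoms: 3-chloroperoxybenzoic acid OOC(=O)c1cccc(Cl)c1
Why: Prilezhaev epoxidation, in which the peracid attacks only the electron-rich 1(10) E-olefin (the 4,5-olefin is deactivated by two allylic acyloxy groups and the other two are conjugated to carbonyls) from the exposed outer face of the ten-membered ring, giving the 1β,10α-oxirane (C1 R, C10 R).

## Compound list

1 | but-2-yn-1-ol | CC#CCO | starting material
2 | sodium oxa-aluminate (five-membered ring Al–O–CH2–CH=C(CH3)–Al, two 2-methoxyethoxy ligands on Al) | [Na+].COCCO[Al-]1(OCCOC)OCC=C1C | intermediate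
3 | (Z)-3-iodobut-2-en-1-ol | C/C(I)=C/CO | intermediate
4 | (Z)-triethyl[(3-iodobut-2-en-1-yl)oxy]silane | C/C(I)=C/CO[Si](CC)(CC)CC | intermediate
5 | (E)-[4-(triethylsilyloxy)but-2-en-2-yl]lithium | C/C([Li])=C/CO[Si](CC)(CC)CC | intermediate
6 | (Z)-2-methyl-4-(triethylsilyloxy)but-2-enal | C/C(C=O)=C/CO[Si](CC)(CC)CC | intermediate
7 | 3-methylbut-3-en-2-one | CC(=O)C(C)=C | starting material
8 | trimethyl[(3-methylbuta-1,3-dien-2-yl)oxy]silane | C=C(O[Si](C)(C)C)C(C)=C | intermediate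
9 | (5S,6Z)-5-hydroxy-2,6-dimethyl-8-(triethylsilyloxy)octa-1,6-dien-3-one | C=C(C)C(=O)C[C@H](O)/C(C)=C\CO[Si](CC)(CC)CC | intermediate
10 | (3S,5S,6Z)-3-hydroxy-2,6-dimethyl-8-(triethylsilyloxy)octa-1,6-dien-5-yl benzoate | C=C(C)[C@@H](O)C[C@H](OC(=O)c1ccccc1)/C(C)=C\CO[Si](CC)(CC)CC | intermediate
11 | methyl 4-bromobut-2-ynoate | COC(=O)C#CCBr | starting material
12 | methyl 4-{[(3S,5S,6Z)-5-(benzoyloxy)-2,6-dimethyl-8-(triethylsilyloxy)octa-1,6-dien-3-yl]oxy}but-2-ynoate | C=C(C)[C@@H](OCC#CC(=O)OC)C[C@H](OC(=O)c1ccccc1)/C(C)=C\CO[Si](CC)(CC)CC | intermediate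
13 | lithium cumulenolate of 12 (1-methoxy-4-alkoxybuta-1,2,3-trien-1-olate, C1 still S) | [Li+].COC([O-])=C=C=CO[C@H](C(C)=C)C[C@H](OC(=O)c1ccccc1)/C(C)=C\CO[Si](CC)(CC)CC | intermediate
14 | lithium (4R)-alkoxide of methyl (4R,6E,9S,10Z)-9-(benzoyloxy)-4-hydroxy-6,10-dimethyl-12-(triethylsilyloxy)dodeca-6,10-dien-2-ynoate | [Li+].COC(=O)C#C[C@H]([O-])C/C(C)=C/C[C@H](OC(=O)c1ccccc1)/C(C)=C\CO[Si](CC)(CC)CC | intermediate
15 | methyl (4R,6E,9S,10Z)-9-(benzoyloxy)-4-(tert-butyldimethylsilyloxy)-6,10-dimethyl-12-(triethylsilyloxy)dodeca-6,10-dien-2-ynoate | COC(=O)C#C[C@H](O[Si](C)(C)C(C)(C)C)C/C(C)=C/C[C@H](OC(=O)c1ccccc1)/C(C)=C\CO[Si](CC)(CC)CC | intermediate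
16 | methyl (2E,4R,6E,9S,10Z)-9-(benzoyloxy)-2-(diisobutylalumanyl)-4-(tert-butyldimethylsilyloxy)-6,10-dimethyl-12-(triethylsilyloxy)dodeca-2,6,10-trienoate | COC(=O)/C([Al](CC(C)C)CC(C)C)=C\[C@H](O[Si](C)(C)C(C)(C)C)C/C(C)=C/C[C@H](OC(=O)c1ccccc1)/C(C)=C\CO[Si](CC)(CC)CC | intermediate
17 | methyl (2Z,4R,6E,9S,10Z)-9-(benzoyloxy)-4-(tert-butyldimethylsilyloxy)-6,10-dimethyl-2-[(4,4,5,5-tetramethyl-1,3,2-dioxaborolan-2-yl)methyl]-12-(triethylsilyloxy)dodeca-2,6,10-trienoate | COC(=O)/C(CB1OC(C)(C)C(C)(C)O1)=C\[C@H](O[Si](C)(C)C(C)(C)C)C/C(C)=C/C[C@H](OC(=O)c2ccccc2)/C(C)=C\CO[Si](CC)(CC)CC | intermediate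
18 | methyl (2Z,4R,6E,9S,10Z)-9-(benzoyloxy)-4-(tert-butyldimethylsilyloxy)-6,10-dimethyl-12-oxo-2-[(4,4,5,5-tetramethyl-1,3,2-dioxaborolan-2-yl)methyl]dodeca-2,6,10-trienoate | COC(=O)/C(CB1OC(C)(C)C(C)(C)O1)=C\[C@H](O[Si](C)(C)C(C)(C)C)C/C(C)=C/C[C@H](OC(=O)c2ccccc2)/C(C)=C\C=O | intermediate
19 | macrocyclic pinacol borate: cyclodeca-1(10)E,4Z-diene with 3β-benzoyloxy, 6α-O-Bpin, 7β-(1-methoxycarbonylvinyl), 7α-H and 8β-(tert-butyldimethylsilyloxy) groups (germacrane numbering) | C=C(C(=O)OC)[C@@H]1[C@H](O[Si](C)(C)C(C)(C)C)C/C(C)=C/C[C@H](OC(=O)c2ccccc2)/C(C)=C\[C@H]1OB3OC(C)(C)C(C)(C)O3 | intermediate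
20 | 3β-benzoyloxy-8β-(tert-butyldimethylsilyloxy)germacra-1(10)E,4Z,11(13)-trien-12,6α-olide | C=C1C(=O)O[C@@H]2/C=C(/C)[C@@H](OC(=O)c3ccccc3)C/C=C(\C)C[C@@H](O[Si](C)(C)C(C)(C)C)[C@@H]12 | intermediate
21 | 3β-benzoyloxy-8β-hydroxygermacra-1(10)E,4Z,11(13)-trien-12,6α-olide | C=C1C(=O)O[C@@H]2/C=C(/C)[C@@H](OC(=O)c3ccccc3)C/C=C(\C)C[C@@H](O)[C@@H]12 | intermediate
22 | (E)-2-methylbut-2-enal | C/C=C(\C)C=O | starting material
23 | (2S,3R)-2,3-dimethyloxirane-2-carbaldehyde | O=C[C@@]1(C)O[C@@H]1C | intermediate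
24 | (2S,3R)-2,3-dimethyloxirane-2-carboxylic acid | OC(=O)[C@@]1(C)O[C@@H]1C | intermediate
25 | 3β-benzoyloxy-8β-[(2S,3R)-2,3-dimethyloxirane-2-carbonyloxy]germacra-1(10)E,4Z,11(13)-trien-12,6α-olide | C=C1C(=O)O[C@@H]2/C=C(/C)[C@@H](OC(=O)c3ccccc3)C/C=C(\C)C[C@@H](OC(=O)[C@@]3(C)O[C@@H]3C)[C@@H]12 | intermediate
26 | CNP0324463.4, (1R,3S,6R,7R,8R,10R)-3-benzoyloxy-1β,10α-epoxy-8-[(2S,3R)-2,3-dimethyloxirane-2-carbonyloxy]germacra-4Z,11(13)-dien-12,6α-olide | C=C1C(=O)O[C@@H]2/C=C(/C)[C@@H](OC(=O)c3ccccc3)C[C@H]3O[C@]3(C)C[C@@H](OC(=O)[C@@]3(C)O[C@@H]3C)[C@@H]12 | target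

## Step count

Total step count: 16. Longest linear sequence: 13 (steps 1, 2, 3, 5, 6, 7, 8, 9, 10, 11, 12, 15, 16).

## The three steps most likely to fail

**Step 8 (new ynoate [2,3]-Wittig rearrangement).** The amide base may add to the ynoate, the cumulenolate may simply be protonated at the α-carbon to an allenoate on work-up, or chirality transfer may be incomplete. The fallback uses the classical propargyl-ether rearrangement, sets out from 10 and comes back at 15. Ag2O-mediated alkylation of 10 with 3-bromoprop-1-yne gives (3S,5S,6Z)-2,6-dimethyl-3-(prop-2-yn-1-yloxy)-8-(triethylsilyloxy)octa-1,6-dien-5-yl benzoate F1. Its dianion (lithium 2,2,6,6-tetramethylpiperidide, 2.2 equiv, THF, −78 to −30 °C) undergoes the known [2,3]-Wittig shift of allyl propargyl ethers through the same envelope to (3R,5E,8S,9Z)-3-hydroxy-5,9-dimethyl-11-(triethylsilyloxy)undeca-5,9-dien-1-yn-8-yl benzoate F2. Silylation (tBuMe2SiOTf, 2,6-lutidine) gives the tert-butyldimethylsilyl ether F3. Oxidative methoxycarbonylation of the terminal alkyne (PdCl2 cat., CuCl2, NaOAc, CO, MeOH) then delivers 15.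

**Step 9 (hydroalumination and borylmethylation).** iBu2AlH may attack the benzoate, and the alkenylalane may lose its geometry through the allenolate. The fallback is hydride-free, sets out from 15 and comes back at 17. Syn-hydrostannation (Bu3SnH, Pd(PPh3)4, THF, 0 °C) gives the methyl (2E)-2-(tributylstannyl) trienoate F4. Iododestannylation (I2, CH2Cl2, 0 °C) gives the methyl (2E)-2-iodo trienoate F5. Negishi coupling with IZnCH2Bpin (from ICH2Bpin and Zn; Pd(PPh3)4, THF, rt) gives 17 with the same olefin geometry.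

**Step 11 (new macrocyclising allylboration–lactonisation).** The ester-deactivated boronate may react only by the uncatalysed background path, with substrate-controlled and possibly wrong C6/C7 configuration, or may oligomerise. The fallback is the organochromium (Nozaki–Hiyama-type Barbier) macrocyclisation that has been used to close germacranolide rings; it sets out from 17 and comes back at 20. Oxidation of the C–B bond (NaBO3·4H2O, THF/H2O) gives the methyl (2Z)-2-(hydroxymethyl) trienoate F6. CBr4/PPh3 gives the methyl (2E)-2-(bromomethyl) trienoate F7. PPTS in MeOH removes the primary silyl group to give the 12-hydroxy bromide F8. MnO2 gives the 12-oxo bromide F9. CrCl2 (THF, 2 mM, rt) forms an allylchromium that equilibrates and adds anti to the enal to give the macrocyclic hydroxy ester F10, which lactonises with PPTS to 20.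

Further compounds
F1 | step 8 | (3S,5S,6Z)-2,6-dimethyl-3-(prop-2-yn-1-yloxy)-8-(triethylsilyloxy)octa-1,6-dien-5-yl benzoate | C=C(C)[C@@H](OCC#C)C[C@H](OC(=O)c1ccccc1)/C(C)=C\CO[Si](CC)(CC)CC
F2 | step 8 | (3R,5E,8S,9Z)-3-hydroxy-5,9-dimethyl-11-(triethylsilyloxy)undeca-5,9-dien-1-yn-8-yl benzoate | C#C[C@H](O)C/C(C)=C/C[C@H](OC(=O)c1ccccc1)/C(C)=C\CO[Si](CC)(CC)CC
F3 | step 8 | (3R,5E,8S,9Z)-3-(tert-butyldimethylsilyloxy)-5,9-dimethyl-11-(triethylsilyloxy)undeca-5,9-dien-1-yn-8-yl benzoate | C#C[C@H](O[Si](C)(C)C(C)(C)C)C/C(C)=C/C[C@H](OC(=O)c1ccccc1)/C(C)=C\CO[Si](CC)(CC)CC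
F4 | step 9 | methyl (2E,4R,6E,9S,10Z)-9-(benzoyloxy)-4-(tert-butyldimethylsilyloxy)-6,10-dimethyl-2-(tributylstannyl)-12-(triethylsilyloxy)dodeca-2,6,10-trienoate | COC(=O)/C([Sn](CCCC)(CCCC)CCCC)=C\[C@H](O[Si](C)(C)C(C)(C)C)C/C(C)=C/C[C@H](OC(=O)c1ccccc1)/C(C)=C\CO[Si](CC)(CC)CC
F5 | step 9 | methyl (2E,4R,6E,9S,10Z)-9-(benzoyloxy)-4-(tert-butyldimethylsilyloxy)-2-iodo-6,10-dimethyl-12-(triethylsilyloxy)dodeca-2,6,10-trienoate | COC(=O)/C(I)=C\[C@H](O[Si](C)(C)C(C)(C)C)C/C(C)=C/C[C@H](OC(=O)c1ccccc1)/C(C)=C\CO[Si](CC)(CC)CC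
F6 | step 11 | methyl (2Z,4R,6E,9S,10Z)-9-(benzoyloxy)-4-(tert-butyldimethylsilyloxy)-2-(hydroxymethyl)-6,10-dimethyl-12-(triethylsilyloxy)dodeca-2,6,10-trienoate | COC(=O)/C(CO)=C\[C@H](O[Si](C)(C)C(C)(C)C)C/C(C)=C/C[C@H](OC(=O)c1ccccc1)/C(C)=C\CO[Si](CC)(CC)CC
F7 | step 11 | methyl (2E,4R,6E,9S,10Z)-9-(benzoyloxy)-2-(bromomethyl)-4-(tert-butyldimethylsilyloxy)-6,10-dimethyl-12-(triethylsilyloxy)dodeca-2,6,10-trienoate | COC(=O)/C(CBr)=C\[C@H](O[Si](C)(C)C(C)(C)C)C/C(C)=C/C[C@H](OC(=O)c1ccccc1)/C(C)=C\CO[Si](CC)(CC)CC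
F8 | step 11 | methyl (2E,4R,6E,9S,10Z)-9-(benzoyloxy)-2-(bromomethyl)-4-(tert-butyldimethylsilyloxy)-12-hydroxy-6,10-dimethyldodeca-2,6,10-trienoate | COC(=O)/C(CBr)=C\[C@H](O[Si](C)(C)C(C)(C)C)C/C(C)=C/C[C@H](OC(=O)c1ccccc1)/C(C)=C\CO
F9 | step 11 | methyl (2E,4R,6E,9S,10Z)-9-(benzoyloxy)-2-(bromomethyl)-4-(tert-butyldimethylsilyloxy)-6,10-dimethyl-12-oxododeca-2,6,10-trienoate | COC(=O)/C(CBr)=C\[C@H](O[Si](C)(C)C(C)(C)C)C/C(C)=C/C[C@H](OC(=O)c1ccccc1)/C(C)=C\C=O
F10 | step 11 | macrocyclic hydroxy ester: cyclodeca-1(10)E,4Z-diene with 3β-benzoyloxy, 6α-hydroxy, 7β-(1-methoxycarbonylvinyl), 7α-H and 8β-(tert-butyldimethylsilyloxy) groups (germacrane numbering) | C=C(C(=O)OC)[C@@H]1[C@H](O[Si](C)(C)C(C)(C)C)C/C(C)=C/C[C@H](OC(=O)c2ccccc2)/C(C)=C\[C@H]1O
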